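Numbering: lactone ring C1(syringyl)–O2–C3(=O)–C4–C5; oxolane ring C4–C5–C6H2–O7–C8(catechol aryl). The plan cuts the oxolane at C4–C8 and C6–O7. It exploits two features: C6 is the one unsubstituted ring carbon, and C4 can bear a second, disposable ester. The C4–C5–C6 triad can therefore stay closed as a three-membered ring until the aldehyde arrives. The precursor is an (R)-2-aroylcyclopropane-1,1-diester. With magnesium iodide and 3,4-bis(benzyloxy)benzaldehyde it should give the 2,4-cis 2-aryl-4-aroyloxolane-3,3-diester in one operation. That operation makes two bonds, one ring and the C8 centre, and carries C5 through unchanged. Ketone reduction, lactonisation, loss of the spare ester and debenzylation complete the target.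

Key step: step 5

Remark: the target SMILES reads as C1 S, C4 R, C5 S, C8 S. All four ring hydrogens lie on one face, so both aryl groups are endo (cis to the other ring). The route is planned for this isomer.

Step 1
Reactants: 1 acetosyringone
Product: 2 1-[4-(benzyloxy)-3,5-dimethoxyphenyl]ethan-1-one
Conditions: BnBr, K2CO3, DMF, 60 °C
Reagents that add atoms: benzyl bromide, BrCc1ccccc1
Why: Williamson ether synthesis on the acidic para-acylphenol; benzyl is chosen because it withstands carbonate, magnesium iodide in THF, ruthenium hydride and hot lithium chloride and is removed at the end without acid or strong base.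

Step 2
Reactants: 2 1-[4-(benzyloxy)-3,5-dimethoxyphenyl]ethan-1-one
Product: 4 1-[4-(benzyloxy)-3,5-dimethoxyphenyl]prop-2-en-1-one, via Mannich base 3 (not isolated)
Conditions: (CH2O)n, i-Pr2NH·TFA (1 equiv), TFA (10 mol %), THF, reflux; BHT added, used at once
Reagents that add atoms: paraformaldehyde (reacts as formaldehyde), C=O
Why: Mannich α-methylenation, in which the enol of 2 attacks the iminium ion formed from formaldehyde and the ammonium salt and Mannich base 3 loses the hindered amine under the same mildly acidic conditions, so the polymerisable enone never meets base.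

Step 3
Reactants: 4 1-[4-(benzyloxy)-3,5-dimethoxyphenyl]prop-2-en-1-one; 5 dimethyl bromomalonate
Product: 7 racemic dimethyl 2-[4-(benzyloxy)-3,5-dimethoxybenzoyl]cyclopropane-1,1-dicarboxylate, via bromo Michael adduct 6 (not isolated)
Conditions: K2CO3, MeCN, 0 → 23 °C, slow addition of 4
Reagents that add atoms: none
Why: Michael-initiated ring closure, in which the bromomalonate anion adds to the terminal carbon (C6) of 4 and the ketone enolate carbon (C5) displaces bromide at C4 (3-exo-tet), the standard entry to 2-acylcyclopropane-1,1-diesters; C5 is formed racemic here.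

Step 4
Reactants: 7 racemic dimethyl 2-[4-(benzyloxy)-3,5-dimethoxybenzoyl]cyclopropane-1,1-dicarboxylate
Product: 8 dimethyl (2R)-2-[4-(benzyloxy)-3,5-dimethoxybenzoyl]cyclopropane-1,1-dicarboxylate
Conditions: preparative chiral SFC, immobilised amylose tris(3,5-dimethylphenylcarbamate) phase, CO2/MeOH
Reagents that add atoms: none
Why: Chromatographic resolution on a polysaccharide chiral stationary phase, routine for activated cyclopropane diesters, fixes C5 as R at the cheapest point of the route and avoids an enantioselective ring closure shown only for β-substituted enones; the collected enantiomer is to be assigned by vibrational circular dichroism or X-ray analysis.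

Step 5
Reactants: 8 dimethyl (2R)-2-[4-(benzyloxy)-3,5-dimethoxybenzoyl]cyclopropane-1,1-dicarboxylate; 9 3,4-bis(benzyloxy)benzaldehyde
Product: 12 dimethyl (2R,4S)-4-[4-(benzyloxy)-3,5-dimethoxybenzoyl]-2-[3,4-bis(benzyloxy)phenyl]oxolane-3,3-dicarboxylate (2,4-cis), via iodo enolate 10 (not isolated), via iodo aldolate 11 (not isolated)
Conditions: MgI2 (1.0 equiv), 9 (1.5 equiv), 4 Å MS, THF, 23 → 50 °C, argon, dark
Reagents that add atoms: none
Why: Proposed new method: Mg(II) chelates the geminal diester, iodide attacks the unhindered C6 in an SN2 sense and releases the chelated malonate enolate 10 (C4–C6 breaks because this enolate is far better stabilised than the aryl ketone enolate that C5–C6 cleavage would give), C4 then adds reversibly to aldehyde 9, and the alkoxide O7 of 11 expels iodide from C6. The closest known reaction types are the magnesium iodide relay ring expansion of acceptor cyclopropanes with imines, the iodide-induced ring-opening aldol of cyclopropyl ketones and the Lewis acid (3+2) of donor–acceptor cyclopropanes with aldehydes; an acceptor-only 1,1-diester has not been taken to an oxolane with an aldehyde in this way. The single ring closes 5-exo-tet, which is irreversible and drains the unfavourable aldol equilibrium, while re-closure of 10 (3-exo-tet) only returns 8. C8 is the one new stereocentre: the two aldolates interconvert by retro-aldol, and the faster closure should be the envelope in which the C8 aryl and the C5 aroyl group are both pseudo-equatorial, which gives the 2,4-cis (2R,4S) isomer. C4 bears two identical esters and is no stereocentre, and no bond to C5 is made or broken, so its configuration is that of 8. The step needs attack at C6 rather than C5, C–C bond formation rather than proton transfer from C5–H, and survival of the benzyl ethers; the steric bias of the CH2 over the flanked CH, the low basicity of the chelated enolate, the non-enolisable aldehyde and a ceiling of 50 °C in a donor solvent are meant to secure these.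

Step 6
Reactants: 12 dimethyl (2R,4S)-4-[4-(benzyloxy)-3,5-dimethoxybenzoyl]-2-[3,4-bis(benzyloxy)phenyl]oxolane-3,3-dicarboxylate
Product: 14 methyl (3S,3aS,6R,6aR)-3-[4-(benzyloxy)-3,5-dimethoxyphenyl]-6-[3,4-bis(benzyloxy)phenyl]-1-oxotetrahydro-1H,3H-furo[3,4-c]furan-6a-carboxylate, via hydroxy diester 13 (not isolated)
Conditions: (S,S)-tethered Ru(II)–TsDPEN chloride (1 mol %), HCO2H/Et3N 5:2, EtOAc, 40 °C; then DBU (0.2 equiv), toluene, 60 °C
Reagents that add atoms: none
Why: Noyori–Ikariya asymmetric transfer hydrogenation followed by base-catalysed lactonisation, in which the (S,S) catalyst seats the aryl group under its η6-arene and delivers hydride to the face giving the (S)-carbinol at C1 (the acetophenone sense), the acidic 5:2 medium leaves C5–H alone, and only the ester cis to the carbinol side chain can close the cis-fused lactone, which makes C4 a defined quaternary centre.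

Step 7
Reactants: 14 methyl (3S,3aS,6R,6aR)-3-[4-(benzyloxy)-3,5-dimethoxyphenyl]-6-[3,4-bis(benzyloxy)phenyl]-1-oxotetrahydro-1H,3H-furo[3,4-c]furan-6a-carboxylate
Product: 15 (3S,3aS,6S,6aR)-3-[4-(benzyloxy)-3,5-dimethoxyphenyl]-6-[3,4-bis(benzyloxy)phenyl]tetrahydro-1H,3H-furo[3,4-c]furan-1-one
Conditions: LiCl (3 equiv), H2O (3 equiv), DMSO, 130 °C
Reagents that add atoms: none
Why: Krapcho dealkoxycarbonylation, in which chloride demethylates the activated ester, the carboxylate loses CO2 and the planar lactone enolate can only be protonated to the cis-fused bicyclo[3.3.0] system, so C4–H ends on the face of C5–H (C4 R) whatever the proton source.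

Step 8
Reactants: 15 (3S,3aS,6S,6aR)-3-[4-(benzyloxy)-3,5-dimethoxyphenyl]-6-[3,4-bis(benzyloxy)phenyl]tetrahydro-1H,3H-furo[3,4-c]furan-1-one
Product: 16 (3S,3aS,6S,6aR)-6-(3,4-dihydroxyphenyl)-3-(4-hydroxy-3,5-dimethoxyphenyl)tetrahydro-1H,3H-furo[3,4-c]furan-1-one (target)
Conditions: H2 (1 atm), 10% Pd/C, pyridine (0.5 equiv), EtOAc, 23 °C, stopped at full conversion
Reagents that add atoms: none
Why: Catalytic hydrogenolysis of three aryl benzyl ethers, in which the unhindered primary PhCH2–OAr bonds should cleave much faster than the hindered secondary C1–O2 and C8–O7 bonds, amine-moderated palladium is reported to slow cleavage of electron-rich benzylic C–O bonds more than that of plain benzyl aryl ethers, and the absence of acid or strong base avoids quinone-methide epimerisation of the endo aryl groups.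

Compound list
1 | acetosyringone, 1-(4-hydroxy-3,5-dimethoxyphenyl)ethan-1-one | CC(=O)c1cc(OC)c(O)c(OC)c1 | starting material
2 | 1-[4-(benzyloxy)-3,5-dimethoxyphenyl]ethan-1-one | CC(=O)c1cc(OC)c(OCc2ccccc2)c(OC)c1 | intermediate
3 | Mannich base, 1-[4-(benzyloxy)-3,5-dimethoxyphenyl]-3-(diisopropylamino)propan-1-one (not isolated) | COc1cc(C(=O)CCN(C(C)C)C(C)C)cc(OC)c1OCc1ccccc1 | intermediate
4 | 1-[4-(benzyloxy)-3,5-dimethoxyphenyl]prop-2-en-1-one | C=CC(=O)c1cc(OC)c(OCc2ccccc2)c(OC)c1 | intermediate
5 | dimethyl bromomalonate | COC(=O)C(Br)C(=O)OC | starting material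
6 | bromo Michael adduct, dimethyl 2-bromo-2-{3-[4-(benzyloxy)-3,5-dimethoxyphenyl]-3-oxopropyl}malonate, reacting as its ketone enolate (not isolated) | COC(=O)C(Br)(CCC(=O)c1cc(OC)c(OCc2ccccc2)c(OC)c1)C(=O)OC | intermediate
7 | racemic dimethyl 2-[4-(benzyloxy)-3,5-dimethoxybenzoyl]cyclopropane-1,1-dicarboxylate | COc1cc(C(=O)C2CC2(C(=O)OC)C(=O)OC)cc(OC)c1OCc1ccccc1 | intermediate
8 | dimethyl (2R)-2-[4-(benzyloxy)-3,5-dimethoxybenzoyl]cyclopropane-1,1-dicarboxylate | COc1cc(C(=O)[C@@H]2CC2(C(=O)OC)C(=O)OC)cc(OC)c1OCc1ccccc1 | intermediate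
9 | 3,4-bis(benzyloxy)benzaldehyde | O=Cc1ccc(OCc2ccccc2)c(OCc2ccccc2)c1 | starting material
10 | iodo enolate, iodomagnesium enolate of dimethyl 2-[1-aroyl-2-iodoethyl]malonate, C5 configuration as in 8 (not isolated) | COc1cc(C(=O)[C@H](CI)C(C(=O)OC)=C(OC)O[Mg]I)cc(OC)c1OCc1ccccc1 | intermediate
11 | iodo aldolate, iodomagnesium alkoxide from addition of C4 of 10 to 9, drawn as the C8 epimer that closes to 12 (not isolated) | COc1cc(C(=O)[C@H](CI)C(C(=O)OC)(C(=O)OC)[C@H](O[Mg]I)c2ccc(OCc3ccccc3)c(OCc3ccccc3)c2)cc(OC)c1OCc1ccccc1 | intermediate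
12 | dimethyl (2R,4S)-4-[4-(benzyloxy)-3,5-dimethoxybenzoyl]-2-[3,4-bis(benzyloxy)phenyl]oxolane-3,3-dicarboxylate, aryl and aroyl cis | COc1cc(C(=O)[C@@H]2CO[C@H](c3ccc(OCc4ccccc4)c(OCc4ccccc4)c3)C2(C(=O)OC)C(=O)OC)cc(OC)c1OCc1ccccc1 | intermediate
13 | hydroxy diester, dimethyl (2R,4S)-4-{(S)-[4-(benzyloxy)-3,5-dimethoxyphenyl](hydroxy)methyl}-2-[3,4-bis(benzyloxy)phenyl]oxolane-3,3-dicarboxylate (not isolated) | COc1cc([C@@H](O)[C@@H]2CO[C@H](c3ccc(OCc4ccccc4)c(OCc4ccccc4)c3)C2(C(=O)OC)C(=O)OC)cc(OC)c1OCc1ccccc1 | intermediate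
14 | methyl (3S,3aS,6R,6aR)-3-[4-(benzyloxy)-3,5-dimethoxyphenyl]-6-[3,4-bis(benzyloxy)phenyl]-1-oxotetrahydro-1H,3H-furo[3,4-c]furan-6a-carboxylate, both aryl groups endo, ester on the convex face | COc1cc([C@H]2OC(=O)[C@]3(C(=O)OC)[C@H]2CO[C@@H]3c2ccc(OCc3ccccc3)c(OCc3ccccc3)c2)cc(OC)c1OCc1ccccc1 | intermediate
15 | (3S,3aS,6S,6aR)-3-[4-(benzyloxy)-3,5-dimethoxyphenyl]-6-[3,4-bis(benzyloxy)phenyl]tetrahydro-1H,3H-furo[3,4-c]furan-1-one | COc1cc([C@H]2OC(=O)[C@@H]3[C@H]2CO[C@@H]3c2ccc(OCc3ccccc3)c(OCc3ccccc3)c2)cc(OC)c1OCc1ccccc1 | intermediate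
16 | (3S,3aS,6S,6aR)-6-(3,4-dihydroxyphenyl)-3-(4-hydroxy-3,5-dimethoxyphenyl)tetrahydro-1H,3H-furo[3,4-c]furan-1-one | COc1cc([C@H]2OC(=O)[C@@H]3[C@H]2CO[C@@H]3c2ccc(O)c(O)c2)cc(OC)c1O | target

Total step count: 8. Longest linear sequence: 8 steps (1 to 16).

Steps most likely to fail

**Step 5 (Proposed new method).**
- What may go wrong:
  - The opened enolate may only re-close without capturing the electron-rich aldehyde.
  - Proton shuffling from C5–H may be followed by loss of hydrogen iodide across C5–C6.
  - Cleavage of C5–C6 may compete with cleavage of C4–C6.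
  - Iodide may take off the crowded central benzyl group.
  - Discrimination between the cis and trans closures may be poor.
- Fallback with known chemistry, setting out from 9 and returning at 12:
  - Knoevenagel condensation of 9 with dimethyl malonate gives dimethyl 2-[3,4-bis(benzyloxy)benzylidene]malonate F1.
  - Benzylation of 4-iodo-2,6-dimethoxyphenol gives 2-(benzyloxy)-5-iodo-1,3-dimethoxybenzene F2.
  - The established palladium-mediated three-component oxolane synthesis follows. Lithium propargyl alkoxide adds to C8 of F1, the malonate enolate attacks the arylpalladium-activated alkyne 5-exo-dig, and reductive elimination delivers the aryl group of F2. This gives the racemic (Z)-4-arylidene oxolane diester F3.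
  - Hydroboration with BH3·SMe2 puts boron on the benzylic C1 and hydrogen on C5 from the face away from the C8 aryl group. Direct PCC oxidation of the borane then gives the racemic cis keto diester F4.
  - Preparative chiral SFC of F4 gives 12.

**Step 6.**
- What may go wrong:
  - The catalyst must override the substrate's own Felkin–Anh preference. Hydride approach anti to the quaternary C4 leads to the C1 epimer, so poor facial selectivity or sluggish turnover is possible.
  - Slow amine-induced epimerisation at C5 would feed the wrong diastereomeric series.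
- Fallback, setting out from 12 and returning at 15 (the substrate bias is used and C1 is then inverted):
  - L-Selectride at −78 °C followed by warming gives the C1-epimeric exo-aryl lactone ester F5.
  - Krapcho dealkoxycarbonylation gives the exo-aryl lactone F6.
  - Lithium hydroxide and careful neutralisation give the hydroxy acid F7.
  - Mitsunobu lactonisation (PPh3, DIAD) activates the benzylic alcohol, and the cis carboxylate displaces it with inversion to give 15.

**Step 7.**
- What may go wrong:
  - At 130 °C the transient lactone enolate may expel O7 by β-elimination, which opens the oxolane.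
  - The strained endo benzylic C1–O2 bond may ionise, which epimerises C1.
- Fallback, setting out from 14 and returning at 15 (the carboxyl group is removed through a radical at room temperature, so no enolate is formed):
  - Lithium iodide in refluxing ethyl acetate demethylates the ester to the lactone carboxylic acid F8.
  - Coupling with 2-mercaptopyridine N-oxide (DCC) gives the thiohydroxamate ester F9.
  - Barton reductive decarboxylation (visible light, t-BuSH, 23 °C) lets the C4 radical take hydrogen on the only face that keeps the cis fusion.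

Further compounds
F1 | step 5 | dimethyl 2-[3,4-bis(benzyloxy)benzylidene]malonate | COC(=O)C(=Cc1ccc(OCc2ccccc2)c(OCc2ccccc2)c1)C(=O)OC
F2 | step 5 | 2-(benzyloxy)-5-iodo-1,3-dimethoxybenzene | COc1cc(I)cc(OC)c1OCc1ccccc1
F3 | step 5 | racemic dimethyl (4Z)-4-[4-(benzyloxy)-3,5-dimethoxybenzylidene]-2-[3,4-bis(benzyloxy)phenyl]oxolane-3,3-dicarboxylate | COc1cc(/C=C2\COC(c3ccc(OCc4ccccc4)c(OCc4ccccc4)c3)C2(C(=O)OC)C(=O)OC)cc(OC)c1OCc1ccccc1
F4 | step 5 | racemic cis keto diester, 1:1 mixture of 12 and its enantiomer | COc1cc(C(=O)[C@@H]2CO[C@H](c3ccc(OCc4ccccc4)c(OCc4ccccc4)c3)C2(C(=O)OC)C(=O)OC)cc(OC)c1OCc1ccccc1.COc1cc(C(=O)[C@H]2CO[C@@H](c3ccc(OCc4ccccc4)c(OCc4ccccc4)c3)C2(C(=O)OC)C(=O)OC)cc(OC)c1OCc1ccccc1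
F5 | step 6 | methyl (3R,3aS,6R,6aR)-3-[4-(benzyloxy)-3,5-dimethoxyphenyl]-6-[3,4-bis(benzyloxy)phenyl]-1-oxotetrahydro-1H,3H-furo[3,4-c]furan-6a-carboxylate, C1 epimer of 14 | COc1cc([C@@H]2OC(=O)[C@]3(C(=O)OC)[C@H]2CO[C@@H]3c2ccc(OCc3ccccc3)c(OCc3ccccc3)c2)cc(OC)c1OCc1ccccc1
F6 | step 6 | (3R,3aS,6S,6aR)-3-[4-(benzyloxy)-3,5-dimethoxyphenyl]-6-[3,4-bis(benzyloxy)phenyl]tetrahydro-1H,3H-furo[3,4-c]furan-1-one, C1 epimer of 15 | COc1cc([C@@H]2OC(=O)[C@@H]3[C@H]2CO[C@@H]3c2ccc(OCc3ccccc3)c(OCc3ccccc3)c2)cc(OC)c1OCc1ccccc1
F7 | step 6 | (2S,3R,4S)-4-{(R)-[4-(benzyloxy)-3,5-dimethoxyphenyl](hydroxy)methyl}-2-[3,4-bis(benzyloxy)phenyl]oxolane-3-carboxylic acid | COc1cc([C@H](O)[C@@H]2CO[C@H](c3ccc(OCc4ccccc4)c(OCc4ccccc4)c3)[C@@H]2C(=O)O)cc(OC)c1OCc1ccccc1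
F8 | step 7 | (3S,3aS,6R,6aR)-3-[4-(benzyloxy)-3,5-dimethoxyphenyl]-6-[3,4-bis(benzyloxy)phenyl]-1-oxotetrahydro-1H,3H-furo[3,4-c]furan-6a-carboxylic acid | COc1cc([C@H]2OC(=O)[C@]3(C(=O)O)[C@H]2CO[C@@H]3c2ccc(OCc3ccccc3)c(OCc3ccccc3)c2)cc(OC)c1OCc1ccccc1
F9 | step 7 | 2-thioxopyridin-1(2H)-yl ester of F8 | COc1cc([C@H]2OC(=O)[C@]3(C(=O)ON4C=CC=CC4=S)[C@H]2CO[C@@H]3c2ccc(OCc3ccccc3)c(OCc3ccccc3)c2)cc(OC)c1OCc1ccccc1
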